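Charge 5.0 mM of starting material against 10.0 mM of solid reagent, which dissolves slowly into partner, and add the free catalyst in portions.

starting material 5.0 mM; solid reagent 10.0 mM; free catalyst 50 µM (in portions, 3); time 3.0 min; the portions of free catalyst follow each other after 1.0 min, the first at the start

    partner + free catalyst → catalyst intermediate A (k1 = 550 M⁻¹ s⁻¹)
    catalyst intermediate B ⇌ free catalyst + product (K2 = 0.0034 M, k2 = 0.53 s⁻¹)
    solid reagent ⇌ partner, rate k3*(cs3 - [partner]) while solid is left; crystals form when [partner] > cs3 (cs3 = 1.8 mM, k3 = 0.0056 s⁻¹)
    starting material + catalyst intermediate A → catalyst intermediate B (k4 = 5800 M⁻¹ s⁻¹)

- solid reagent is a solid; its amount is given per volume of the solution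
- at the start none of the solid reagent is in solution
- the reaction counts as stopped when no species that holds the starting material changes by six tenths of a point or more over the second half of the time
- run time (flask): 3.0 min

* why nothing more happens at 3.0 min, or that something still does (for what has run out or reacted, a solid counts together with what of it has only dissolved) (no working catalyst is left / forward and back rates have come level / it is still moving / the partner has run out first / all of the starting material has reacted)
* product at 3.0 min, in percent of the starting material charged

Compare the two steps that load the catalyst. Free catalyst takes up partner at k1[partner]; catalyst intermediate A takes up starting material at the pseudo-first-order k4[starting material]. Put starting material at its charge and [partner] at its highest, the solubility, and k4[starting material]/(k1[partner]) comes to 29.3: call this the capture ratio. So catalyst intermediate A goes on faster than free catalyst finds partner, and the rate is zero order in starting material, with k1[partner][free catalyst] as the step to reckon by.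

Now bound the partner. Dissolution gives at most k3·cs3 = 10.1 µM s⁻¹, so 1.81 mM at most in 3.0 min, and product stays under 36.3% of the charge. Stop there: this is a ceiling, not a yield.

The forecast says it is still moving, with product at 18% (15% to 21%) and “starting material, solid and active catalyst all still present”. That is half of my ceiling.

The flask gives it is still moving, with product at 17.9%. A charge of free catalyst of 30.8 µM or 81.3 µM moves that answer out of the forecast's range. Put this flask's readings at 3.00 min into the capture ratio: it stands at 88.6, above the 29.3 reckoned at the solubility, and free catalyst at 56.3% of the catalyst, divided by it, gives 0.635%, where catalyst intermediate A reads 0.635%. In the neighbour flask with 20 mM of starting material, the ratio at 3.00 min is 416, and its product is 0.899 mM, against 0.897 mM in the flask charged with 5.0 mM.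

Its constants come from no measurement; the rest is arithmetic.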